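**Retrosynthetic overview**
1. Target 25 ⇐ global desilylation of 24; 24 ⇐ loss of MeOH from acetal 23; 23 ⇐ loss of HCl from cycloadduct 22.
2. Key step: intramolecular inverse-demand hetero-Diels–Alder of enone/enol ether 21. The [4+2] forms pyran ring B (O2–C1 and C4a–C8a bonds) and closes carbocyclic ring A as the tether ring in the same event.
3. 21 ⇐ Michael union (C5–C4a) of dichloromethyl ketone 8 with enynone 20; the gem-dichloride blocks enolisation and later delivers the C5 chloro-enone.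
4. 8 ⇐ L-lactic acid: dioxolanone 3, aldol with 3-methoxyacrolein (C7 from lactic acid, C8 set by the aldol), then LiCHCl2.
5. 20 ⇐ L-isoleucine (C4′ and C5′ bought, C3′ by chelation-controlled MeMgBr addition), stannylvinyl addition and Stille acylation.

Assumption: (E)-3-methoxyacrolein, (E)-1,2-bis(tributylstannyl)ethene and 3-(trimethylsilyl)propiolic acid are taken as catalogue chemicals. Ring atoms are numbered as in isochromene (O2, C1, C3–C8a).

**Step 1**
Reactants: 1 L-lactic acid; 2 pivaldehyde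
Product: 3 (2S,5S)-2-tert-butyl-5-methyl-1,3-dioxolan-4-one
Conditions: TsOH·H2O (cat.), H2SO4 (cat.), pentane, reflux, Dean–Stark; crystallise the cis isomer from pentane at −78 °C
Reagents that add atoms: none
Why: Acid-catalysed acetalisation (Seebach self-regeneration-of-stereocentres acetal) in which the lactic acid stereocentre steers the new acetal carbon to the cis (2S) configuration, enriched by crystallisation.

**Step 2**
Reactants: 3 (2S,5S)-2-tert-butyl-5-methyl-1,3-dioxolan-4-one; 4 (E)-3-methoxyacrolein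
Product: 6 (2S,5R)-2-tert-butyl-5-[(1R,2E)-3-methoxy-1-(triethylsilyloxy)prop-2-en-1-yl]-5-methyl-1,3-dioxolan-4-one, via lithium aldolate 5 (not isolated)
Conditions: LiN(iPr)2, THF, −78 °C; 4, −78 °C; then Et3SiOTf, −78 → −40 °C; aq. NaHCO3; chromatography on Et3N-washed silica
Reagents that add atoms: triethylsilyl trifluoromethanesulfonate, CC[Si](CC)(CC)OS(=O)(=O)C(F)(F)F
Why: Seebach aldol addition in which the enolate is attacked anti to tert-butyl (net retention, fixing the future C7) and a Zimmerman–Traxler chair with the enolate methyl cis to O–Li is expected to set the carbinol (future C8) as 1R, the acid-labile aldolate being silylated in situ.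

**Step 3**
Reactants: 6 (2S,5R)-2-tert-butyl-5-[(1R,2E)-3-methoxy-1-(triethylsilyloxy)prop-2-en-1-yl]-5-methyl-1,3-dioxolan-4-one
Product: 7 (3R,4R,5E)-1,1-dichloro-3-hydroxy-6-methoxy-3-methyl-4-(triethylsilyloxy)hex-5-en-2-one
Conditions: CH2Cl2 (3 equiv), LiN(iPr)2 (2.5 equiv), THF, −100 °C; then 6, −100 → −78 °C; sat. NH4Cl at −78 °C
Reagents that add atoms: dichloromethane (as dichloromethyllithium), ClCCl
Why: Nucleophilic acyl substitution by the carbenoid dichloromethyllithium on the acylal carbonyl, whose collapse expels pivaldehyde and leaves the acidic dichloro ketone as its enolate until quench, so no second addition occurs and no stereocentre is touched.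

**Step 4**
Reactants: 7 (3R,4R,5E)-1,1-dichloro-3-hydroxy-6-methoxy-3-methyl-4-(triethylsilyloxy)hex-5-en-2-one
Product: 8 (3R,4R,5E)-1,1-dichloro-6-methoxy-3-methyl-4-(triethylsilyloxy)-3-(trimethylsilyloxy)hex-5-en-2-one
Conditions: 1-(trimethylsilyl)imidazole, CH2Cl2, rt
Reagents that add atoms: 1-(trimethylsilyl)imidazole, C[Si](C)(C)n1ccnc1
Why: Neutral O-silylation of the tertiary alcohol, which would otherwise close by 5-exo oxa-Michael addition onto the enone made in step 12.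

**Step 5**
Reactants: 9 L-isoleucine
Product: 10 (2S,3S)-2-hydroxy-3-methylpentanoic acid
Conditions: NaNO2, 1 M H2SO4, H2O, 0 °C → rt
Reagents that add atoms: water, O
Why: Diazotisation of the α-amino acid with net retention through the α-lactone (double inversion), so both bought stereocentres stay (2S,3S).

**Step 6**
Reactants: 10 (2S,3S)-2-hydroxy-3-methylpentanoic acid
Product: 11 (2S,3S)-2-hydroxy-N-methoxy-N,3-dimethylpentanamide
Conditions: MeNH(OMe)·HCl, EDC·HCl, HOBt, N-methylmorpholine, CH2Cl2, 0 °C → rt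
Reagents that add atoms: N,O-dimethylhydroxylamine hydrochloride, CNOC.Cl
Why: Carbodiimide amide coupling to the Weinreb amide, with HOBt suppressing epimerisation of the α-centre.

**Step 7**
Reactants: 11 (2S,3S)-2-hydroxy-N-methoxy-N,3-dimethylpentanamide; 12 (E)-1,2-bis(tributylstannyl)ethene
Product: 14 (1E,4S,5S)-4-hydroxy-5-methyl-1-(tributylstannyl)hept-1-en-3-one, via (E)-2-(tributylstannyl)ethenyllithium 13 (not isolated)
Conditions: 12, n-BuLi, THF, −78 °C; add to 11 pre-treated with LiN(SiMe3)2 (1.0 equiv), THF, −78 → −40 °C; sat. NH4Cl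
Reagents that add atoms: none
Why: Tin–lithium exchange followed by Weinreb ketone synthesis, where the chelated tetrahedral intermediate stops at the ketone, the α-alkoxide prevents enolisation of C4 and the E geometry is retained.

**Step 8**
Reactants: 14 (1E,4S,5S)-4-hydroxy-5-methyl-1-(tributylstannyl)hept-1-en-3-one
Product: 15 (1E,3R,4S,5S)-3,5-dimethyl-1-(tributylstannyl)hept-1-ene-3,4-diol
Conditions: MeMgBr (3.5 equiv), Et2O/CH2Cl2, −78 → −40 °C; sat. NH4Cl
Reagents that add atoms: methylmagnesium bromide, C[Mg]Br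
Why: Cram chelate-controlled 1,2-Grignard addition in which magnesium bridges the α-alkoxide and the carbonyl and methyl enters anti to the sec-butyl group, giving the 3R tertiary carbinol.

**Step 9**
Reactants: 15 (1E,3R,4S,5S)-3,5-dimethyl-1-(tributylstannyl)hept-1-ene-3,4-diol
Product: 16 tributyl[(1E,3R,4S,5S)-3,5-dimethyl-3,4-bis(triethylsilyloxy)hept-1-en-1-yl]stannane
Conditions: Et3SiOTf, 2,6-lutidine, CH2Cl2, −78 → 0 °C
Reagents that add atoms: triethylsilyl trifluoromethanesulfonate, CC[Si](CC)(CC)OS(=O)(=O)C(F)(F)F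
Why: Silyl triflate silylation of both hydroxyls, buffered by lutidine so the vinylstannane is not protodestannylated, to keep them out of the acylation and Michael steps.

**Step 10**
Reactants: 16 tributyl[(1E,3R,4S,5S)-3,5-dimethyl-3,4-bis(triethylsilyloxy)hept-1-en-1-yl]stannane; 17 3-(trimethylsilyl)prop-2-ynoic acid
Product: 19 (4E,6R,7S,8S)-6,8-dimethyl-6,7-bis(triethylsilyloxy)-1-(trimethylsilyl)dec-4-en-1-yn-3-one, via 3-(trimethylsilyl)prop-2-ynoyl chloride 18 (not isolated)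
Conditions: 17, (COCl)2, DMF (cat.), CH2Cl2, 0 °C → rt, evaporate; then 16, Pd(PPh3)4 (5 mol%), THF, 50 °C
Reagents that add atoms: none
Why: Stille acylation of the vinylstannane by the acid chloride, which transfers the alkenyl group with retention of the E geometry.

**Step 11**
Reactants: 19 (4E,6R,7S,8S)-6,8-dimethyl-6,7-bis(triethylsilyloxy)-1-(trimethylsilyl)dec-4-en-1-yn-3-one
Product: 20 (4E,6R,7S,8S)-6,8-dimethyl-6,7-bis(triethylsilyloxy)dec-4-en-1-yn-3-one
Conditions: Na2B4O7·10H2O, MeOH/THF/H2O, rt, short reaction time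
Reagents that add atoms: none
Why: Protodesilylation of the electron-poor alkynylsilane under mild borate buffer, which leaves the triethylsilyl ethers intact.

**Step 12**
Reactants: 8 (3R,4R,5E)-1,1-dichloro-6-methoxy-3-methyl-4-(triethylsilyloxy)-3-(trimethylsilyloxy)hex-5-en-2-one; 20 (4E,6R,7S,8S)-6,8-dimethyl-6,7-bis(triethylsilyloxy)dec-4-en-1-yn-3-one
Product: 21 (1E,3R,4R,7E,10E,12R,13S,14S)-6,6-dichloro-1-methoxy-4,12,14-trimethyl-3,12,13-tris(triethylsilyloxy)-4-(trimethylsilyloxy)hexadeca-1,7,10-triene-5,9-dione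
Conditions: DABCO (10 mol%), CH2Cl2, 0 °C → rt
Reagents that add atoms: none
Why: Amine-catalysed Michael addition of the dichloro carbon acid to the ynone terminus (through the β-ammonium enone) gives the E enone, and the resulting quaternary CCl2 carbon cannot enolise into a pyrylium-forming ene-dione.

**Step 13**
Reactants: 21 (1E,3R,4R,7E,10E,12R,13S,14S)-6,6-dichloro-1-methoxy-4,12,14-trimethyl-3,12,13-tris(triethylsilyloxy)-4-(trimethylsilyloxy)hexadeca-1,7,10-triene-5,9-dione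
Product: 23 (7R,8R)-5-chloro-3-[(1E,3R,4S,5S)-3,5-dimethyl-3,4-bis(triethylsilyloxy)hept-1-en-1-yl]-1-methoxy-7-methyl-8-(triethylsilyloxy)-7-(trimethylsilyloxy)-1,7,8,8a-tetrahydro-6H-isochromen-6-one (C1/C8a epimer mixture), via hetero-Diels–Alder cycloadduct 22 (not isolated)
Conditions: PhMe (0.01 M), BHT (cat.), 110 °C, sealed tube; then DBU (1.2 equiv), 0 °C → rt
Reagents that add atoms: none
Why: Intramolecular inverse-electron-demand hetero-Diels–Alder reaction of the enone (oxadiene, activated by the CCl2–C=O group) with the enol ether forms ring B and closes ring A at once, the new C1, C4a and C8a centres being transient, and DBU then effects E2 dehydrochlorination to the C4a=C5 chloro-enone.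

**Step 14**
Reactants: 23 (7R,8R)-5-chloro-3-[(1E,3R,4S,5S)-3,5-dimethyl-3,4-bis(triethylsilyloxy)hept-1-en-1-yl]-1-methoxy-7-methyl-8-(triethylsilyloxy)-7-(trimethylsilyloxy)-1,7,8,8a-tetrahydro-6H-isochromen-6-one
Product: 24 (7R,8R)-5-chloro-3-[(1E,3R,4S,5S)-3,5-dimethyl-3,4-bis(triethylsilyloxy)hept-1-en-1-yl]-7-methyl-8-(triethylsilyloxy)-7-(trimethylsilyloxy)-7,8-dihydro-6H-isochromen-6-one
Conditions: Me3SiOTf, iPr2NEt, CH2Cl2, −78 → 0 °C
Reagents that add atoms: none
Why: Gassman-type silyl triflate/amine elimination of methanol from the mixed acetal through the oxocarbenium ion, where loss of the γ-acidic C8a–H gives the fully conjugated vinylogous pyranone without touching C7 or C8.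

**Step 15**
Reactants: 24 (7R,8R)-5-chloro-3-[(1E,3R,4S,5S)-3,5-dimethyl-3,4-bis(triethylsilyloxy)hept-1-en-1-yl]-7-methyl-8-(triethylsilyloxy)-7-(trimethylsilyloxy)-7,8-dihydro-6H-isochromen-6-one
Product: 25 (7R,8R)-5-chloro-3-[(1E,3R,4S,5S)-3,4-dihydroxy-3,5-dimethylhept-1-en-1-yl]-7,8-dihydroxy-7-methyl-7,8-dihydro-6H-isochromen-6-one (target)
Conditions: HF·pyridine, pyridine, THF, 0 °C → rt
Reagents that add atoms: none
Why: Fluoride-mediated global desilylation under buffered conditions that spare the allylic alcohols and the chloro-enone.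

**Compound list**
1 | L-lactic acid, (S)-2-hydroxypropanoic acid | C[C@H](O)C(=O)O | starting material
2 | pivaldehyde (2,2-dimethylpropanal) | CC(C)(C)C=O | starting material
3 | (2S,5S)-2-tert-butyl-5-methyl-1,3-dioxolan-4-one | C[C@@H]1O[C@H](C(C)(C)C)OC1=O | intermediate
4 | (E)-3-methoxyacrolein, (2E)-3-methoxyprop-2-enal | CO/C=C/C=O | starting material
5 | lithium alkoxide of (2S,5R)-2-tert-butyl-5-[(1R,2E)-1-hydroxy-3-methoxyprop-2-en-1-yl]-5-methyl-1,3-dioxolan-4-one (lithium aldolate) | C[C@]1([C@H](O[Li])/C=C/OC)O[C@H](C(C)(C)C)OC1=O | intermediate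
6 | (2S,5R)-2-tert-butyl-5-[(1R,2E)-3-methoxy-1-(triethylsilyloxy)prop-2-en-1-yl]-5-methyl-1,3-dioxolan-4-one | C[C@]1([C@H](O[Si](CC)(CC)CC)/C=C/OC)O[C@H](C(C)(C)C)OC1=O | intermediate
7 | (3R,4R,5E)-1,1-dichloro-3-hydroxy-6-methoxy-3-methyl-4-(triethylsilyloxy)hex-5-en-2-one | ClC(Cl)C(=O)[C@](C)(O)[C@H](O[Si](CC)(CC)CC)/C=C/OC | intermediate
8 | (3R,4R,5E)-1,1-dichloro-6-methoxy-3-methyl-4-(triethylsilyloxy)-3-(trimethylsilyloxy)hex-5-en-2-one | ClC(Cl)C(=O)[C@](C)(O[Si](C)(C)C)[C@H](O[Si](CC)(CC)CC)/C=C/OC | intermediate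
9 | L-isoleucine | CC[C@H](C)[C@H](N)C(=O)O | starting material
10 | (2S,3S)-2-hydroxy-3-methylpentanoic acid | CC[C@H](C)[C@H](O)C(=O)O | intermediate
11 | (2S,3S)-2-hydroxy-N-methoxy-N,3-dimethylpentanamide | CC[C@H](C)[C@H](O)C(=O)N(C)OC | intermediate
12 | (E)-1,2-bis(tributylstannyl)ethene | CCCC[Sn](CCCC)(CCCC)/C=C/[Sn](CCCC)(CCCC)CCCC | starting material
13 | (E)-2-(tributylstannyl)ethenyllithium | [Li]/C=C/[Sn](CCCC)(CCCC)CCCC | intermediate
14 | (1E,4S,5S)-4-hydroxy-5-methyl-1-(tributylstannyl)hept-1-en-3-one | CC[C@H](C)[C@H](O)C(=O)/C=C/[Sn](CCCC)(CCCC)CCCC | intermediate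
15 | (1E,3R,4S,5S)-3,5-dimethyl-1-(tributylstannyl)hept-1-ene-3,4-diol | CC[C@H](C)[C@H](O)[C@](C)(O)/C=C/[Sn](CCCC)(CCCC)CCCC | intermediate
16 | tributyl[(1E,3R,4S,5S)-3,5-dimethyl-3,4-bis(triethylsilyloxy)hept-1-en-1-yl]stannane | CC[C@H](C)[C@H](O[Si](CC)(CC)CC)[C@](C)(O[Si](CC)(CC)CC)/C=C/[Sn](CCCC)(CCCC)CCCC | intermediate
17 | 3-(trimethylsilyl)prop-2-ynoic acid | C[Si](C)(C)C#CC(=O)O | starting material
18 | 3-(trimethylsilyl)prop-2-ynoyl chloride | C[Si](C)(C)C#CC(=O)Cl | intermediate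
19 | (4E,6R,7S,8S)-6,8-dimethyl-6,7-bis(triethylsilyloxy)-1-(trimethylsilyl)dec-4-en-1-yn-3-one | CC[C@H](C)[C@H](O[Si](CC)(CC)CC)[C@](C)(O[Si](CC)(CC)CC)/C=C/C(=O)C#C[Si](C)(C)C | intermediate
20 | (4E,6R,7S,8S)-6,8-dimethyl-6,7-bis(triethylsilyloxy)dec-4-en-1-yn-3-one | CC[C@H](C)[C@H](O[Si](CC)(CC)CC)[C@](C)(O[Si](CC)(CC)CC)/C=C/C(=O)C#C | intermediate
21 | (1E,3R,4R,7E,10E,12R,13S,14S)-6,6-dichloro-1-methoxy-4,12,14-trimethyl-3,12,13-tris(triethylsilyloxy)-4-(trimethylsilyloxy)hexadeca-1,7,10-triene-5,9-dione | CC[C@H](C)[C@H](O[Si](CC)(CC)CC)[C@](C)(O[Si](CC)(CC)CC)/C=C/C(=O)/C=C/C(Cl)(Cl)C(=O)[C@](C)(O[Si](C)(C)C)[C@H](O[Si](CC)(CC)CC)/C=C/OC | intermediate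
22 | (7R,8R)-5,5-dichloro-3-[(1E,3R,4S,5S)-3,5-dimethyl-3,4-bis(triethylsilyloxy)hept-1-en-1-yl]-1-methoxy-7-methyl-8-(triethylsilyloxy)-7-(trimethylsilyloxy)-1,4a,5,7,8,8a-hexahydro-6H-isochromen-6-one (C1/C4a/C8a diastereomer mixture) | CC[C@H](C)[C@H](O[Si](CC)(CC)CC)[C@](C)(O[Si](CC)(CC)CC)/C=C/C1=CC2C(Cl)(Cl)C(=O)[C@](C)(O[Si](C)(C)C)[C@H](O[Si](CC)(CC)CC)C2C(OC)O1 | intermediate
23 | (7R,8R)-5-chloro-3-[(1E,3R,4S,5S)-3,5-dimethyl-3,4-bis(triethylsilyloxy)hept-1-en-1-yl]-1-methoxy-7-methyl-8-(triethylsilyloxy)-7-(trimethylsilyloxy)-1,7,8,8a-tetrahydro-6H-isochromen-6-one (C1/C8a epimer mixture) | CC[C@H](C)[C@H](O[Si](CC)(CC)CC)[C@](C)(O[Si](CC)(CC)CC)/C=C/C1=CC2=C(Cl)C(=O)[C@](C)(O[Si](C)(C)C)[C@H](O[Si](CC)(CC)CC)C2C(OC)O1 | intermediate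
24 | (7R,8R)-5-chloro-3-[(1E,3R,4S,5S)-3,5-dimethyl-3,4-bis(triethylsilyloxy)hept-1-en-1-yl]-7-methyl-8-(triethylsilyloxy)-7-(trimethylsilyloxy)-7,8-dihydro-6H-isochromen-6-one | CC[C@H](C)[C@H](O[Si](CC)(CC)CC)[C@](C)(O[Si](CC)(CC)CC)/C=C/C1=CC2=C(Cl)C(=O)[C@](C)(O[Si](C)(C)C)[C@H](O[Si](CC)(CC)CC)C2=CO1 | intermediate
25 | (7R,8R)-5-chloro-3-[(1E,3R,4S,5S)-3,4-dihydroxy-3,5-dimethylhept-1-en-1-yl]-7,8-dihydroxy-7-methyl-7,8-dihydro-6H-isochromen-6-one | CC[C@H](C)[C@H](O)[C@](C)(O)/C=C/C1=CC2=C(Cl)C(=O)[C@](C)(O)[C@H](O)C2=CO1 | target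

**Step count**
Total: 15 steps. Longest linear sequence: 11 steps (9 → 25, steps 5–15); the lactic acid branch is 8 steps (steps 1–4 and 12–15).

**Steps most likely to fail**

Step 13 (cycloaddition of an enone that carries only one carbonyl, next to a quaternary CCl2 carbon).

Step 3 (organolithium attack on a hindered dioxolanone carbonyl while pivaldehyde is released beside a dichloro enolate). The fallback sets out from 6 and comes back at 7. LiAlH4 (THF, 0 °C) reduces the dioxolanone to the diol (2S,3R,4E)-5-methoxy-2-methyl-3-(triethylsilyloxy)pent-4-ene-1,2-diol F4. Parikh–Doering oxidation (SO3·pyridine, DMSO, iPr2NEt) gives the aldehyde (2R,3R,4E)-2-hydroxy-5-methoxy-2-methyl-3-(triethylsilyloxy)pent-4-enal F5. Dichloromethyllithium adds to this unhindered aldehyde (−100 °C) to give the dichlorohydrin (3S,4R,5E)-1,1-dichloro-6-methoxy-3-methyl-4-(triethylsilyloxy)hex-5-ene-2,3-diol F6 as a C2 epimer mixture, and Dess–Martin periodinane buffered with NaHCO3 oxidises the secondary carbinol to 7.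

Step 2 (diastereoselectivity at the carbinol and lability of the adduct). The fallback sets C8 by ketone reduction instead of by the aldol, sets out from 3 and comes back at 6. The aldol of 3 with 4 is run without the silyl quench and the carbinol-epimeric alcohols (2S,5R)-2-tert-butyl-5-[(2E)-1-hydroxy-3-methoxyprop-2-en-1-yl]-5-methyl-1,3-dioxolan-4-one F1 are isolated. MnO2 (CH2Cl2) oxidises them to the β-keto lactone (2S,5R)-2-tert-butyl-5-[(2E)-3-methoxyprop-2-enoyl]-5-methyl-1,3-dioxolan-4-one F2. Zn(BH4)2 (Et2O, −78 °C) reduces the zinc chelate of the two carbonyls from the face of the ring oxygen, away from methyl and tert-butyl, to the single alcohol (2S,5R)-2-tert-butyl-5-[(1R,2E)-1-hydroxy-3-methoxyprop-2-en-1-yl]-5-methyl-1,3-dioxolan-4-one F3, which Et3SiCl/imidazole converts to 6.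

**Further compounds**
F1 | step 2 | (2S,5R)-2-tert-butyl-5-[(2E)-1-hydroxy-3-methoxyprop-2-en-1-yl]-5-methyl-1,3-dioxolan-4-one (carbinol epimers) | C[C@]1(C(O)/C=C/OC)O[C@H](C(C)(C)C)OC1=O
F2 | step 2 | (2S,5R)-2-tert-butyl-5-[(2E)-3-methoxyprop-2-enoyl]-5-methyl-1,3-dioxolan-4-one | C[C@]1(C(=O)/C=C/OC)O[C@H](C(C)(C)C)OC1=O
F3 | step 2 | (2S,5R)-2-tert-butyl-5-[(1R,2E)-1-hydroxy-3-methoxyprop-2-en-1-yl]-5-methyl-1,3-dioxolan-4-one | C[C@]1([C@H](O)/C=C/OC)O[C@H](C(C)(C)C)OC1=O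
F4 | step 3 | (2S,3R,4E)-5-methoxy-2-methyl-3-(triethylsilyloxy)pent-4-ene-1,2-diol | OC[C@](C)(O)[C@H](O[Si](CC)(CC)CC)/C=C/OC
F5 | step 3 | (2R,3R,4E)-2-hydroxy-5-methoxy-2-methyl-3-(triethylsilyloxy)pent-4-enal | O=C[C@](C)(O)[C@H](O[Si](CC)(CC)CC)/C=C/OC
F6 | step 3 | (3S,4R,5E)-1,1-dichloro-6-methoxy-3-methyl-4-(triethylsilyloxy)hex-5-ene-2,3-diol (C2 epimers) | ClC(Cl)C(O)[C@](C)(O)[C@H](O[Si](CC)(CC)CC)/C=C/OC
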